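**Retrosynthetic overview**

1. The last skeletal bond made is C4 (unit 2)–C8 (unit 3). A bromine-capped upper dimer carrying a 2-ethoxyethoxy leaving group at C4 of unit 2 (18) is coupled with octa-O-benzylprocyanidin B2 (20), and global hydrogenolysis follows.
2. The strategy rests on one feature: C4 of unit 1 is a diarylmethine bonded to C4a of ring A of unit 1 and to C6 of unit 2, and the 2,3-trans-3,4-trans array C2/C3/C4 of unit 1 can be derived from C4 alone.
3. Ring C of unit 1 is therefore closed as a 4H-chromene by a catalyst-controlled phenol + enone [3+3] annulation (bonds C4–C4a and O1–C2). Syn hydroboration anti to the C4 aryl then sets C2 and C3.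
4. The enone hangs on C6 of unit 2 and comes from (−)-epicatechin: benzylation, C8 bromination, C6 iodination, I/Mg exchange–formylation, Claisen–Schmidt condensation.
5. Ring order: every ring of units 2–4 and rings A and B of unit 1 are bought in; ring C of unit 1 is the only ring formed (step 8).

Key step: step 8

Assumptions: the (R)-configured phosphoramide is taken to give the 4S (4α) adduct; if the induction has the opposite sense, its enantiomer is used, since the stereocentres of unit 2 are too remote to matter. 3,5-Bis(benzyloxy)phenol is bought. Flavan numbering (O1, C2, C3, C4, C4a, C5–C8, C8a; rings A, B, C) is used for each unit, and units are counted 1 to 4 from the top of the chain.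

**Route**

Step 1
Reactants: 1 (−)-epicatechin
Product: 2 tetra-O-benzylepicatechin (5,7,3′,4′-tetra-O-benzyl-(−)-epicatechin; 3-OH free)
Conditions: BnBr (4.4 equiv), K2CO3, DMF, 0 °C to rt, N2
Reagents that add atoms: benzyl bromide, BrCc1ccccc1
Why: Williamson etherification with a weak base alkylates the four phenols only and avoids the base-induced C2 epimerisation of the free polyphenol, so the 2R,3R centres are kept.

Step 2
Reactants: 2 tetra-O-benzylepicatechin
Product: 3 penta-O-benzylepicatechin (3,5,7,3′,4′-penta-O-benzyl-(−)-epicatechin)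
Conditions: NaH, BnBr, DMF, 0 °C to rt
Reagents that add atoms: benzyl bromide, BrCc1ccccc1
Why: Williamson etherification of the secondary alcohol is safe once no phenol is free, because ring opening through a quinone methide (the epimerisation path) is then closed.

Step 3
Reactants: 3 penta-O-benzylepicatechin
Product: 4 penta-O-benzyl-8-bromoepicatechin
Conditions: NBS (1.0 equiv), CH2Cl2, −78 °C to 0 °C
Reagents that add atoms: N-bromosuccinimide, O=C1CCC(=O)N1Br
Why: Electrophilic aromatic bromination of the phloroglucinol-type ring A of benzylated flavan-3-ols takes place at C8 at low temperature, and the catechol ring B is much less activated.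

Step 4
Reactants: 4 penta-O-benzyl-8-bromoepicatechin
Product: 5 penta-O-benzyl-8-bromo-6-iodoepicatechin
Conditions: NIS (1.2 equiv), TFA (cat.), MeCN/CH2Cl2, 0 °C to rt
Reagents that add atoms: N-iodosuccinimide, O=C1CCC(=O)N1I
Why: Electrophilic aromatic iodination can only go to C6, the last free ring A position, which lies between two benzyloxy groups and para to O1.

Step 5
Reactants: 5 penta-O-benzyl-8-bromo-6-iodoepicatechin
Product: 7 penta-O-benzyl-8-bromoepicatechin-6-carbaldehyde, via C6 arylmagnesium chloride 6 (not isolated)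
Conditions: i-PrMgCl·LiCl (1.1 equiv), THF, −40 °C; DMF, −40 °C to 0 °C; aq NH4Cl
Reagents that add atoms: N,N-dimethylformamide, CN(C)C=O (formyl carbon and oxygen of 7); isopropylmagnesium chloride–lithium chloride, CC(C)[Mg]Cl.[Li+].[Cl-] (the MgCl of 6 only)
Why: Iodine–magnesium exchange is far faster at the aryl iodide than at the aryl bromide and is helped by the two ortho benzyloxy groups, and the arylmagnesium is then formylated by DMF (Bouveault aldehyde synthesis), which places the one-carbon handle at C6.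

Step 6
Reactants: 8 3′,4′-dihydroxyacetophenone
Product: 9 3′,4′-bis(benzyloxy)acetophenone
Conditions: BnBr (2.2 equiv), K2CO3, DMF, 60 °C
Reagents that add atoms: benzyl bromide, BrCc1ccccc1
Why: Williamson etherification of both phenols proceeds under weak base, and the aryl methyl ketone does not enolise under these conditions.

Step 7
Reactants: 7 penta-O-benzyl-8-bromoepicatechin-6-carbaldehyde; 9 3′,4′-bis(benzyloxy)acetophenone
Product: 10 enone (E)-1-[3,4-bis(benzyloxy)phenyl]-3-(penta-O-benzyl-8-bromoepicatechin-6-yl)prop-2-en-1-one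
Conditions: KOH, EtOH/THF, rt to 50 °C
Reagents that add atoms: none
Why: Claisen–Schmidt condensation of a non-enolisable 2,6-dialkoxybenzaldehyde with an aryl methyl ketone gives the E-enone by E1cB dehydration under thermodynamic control, and no stereocentre of unit 2 is base-labile with all phenols capped.

Step 8
Reactants: 10 enone; 11 3,5-bis(benzyloxy)phenol
Product: 13 (4S)-5,7-bis(benzyloxy)-2-[3,4-bis(benzyloxy)phenyl]-4-(penta-O-benzyl-8-bromoepicatechin-6-yl)-4H-chromene, via Friedel–Crafts ketone adduct 12 (not isolated)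
Conditions: (R)-3,3′-bis(2,4,6-triisopropylphenyl)-BINOL N-triflyl phosphoramide (10 mol %), 11 (1.3 equiv), 5 Å MS, toluene, −20 °C to rt, Ar, dark
Reagents that add atoms: none
Why: Proposed new method: the phosphoramide protonates or hydrogen-bonds the carbonyl of 10 while its P=O oxygen binds the OH of 11, so the ring carbon ortho to that OH adds to the β carbon (conjugate Friedel–Crafts alkylation, C4–C4a), and the phenol oxygen of 12 then closes ring C of unit 1 by 6-exo-trig hemiketalisation and acid-catalysed loss of water (O1–C2) to give the 4H-chromene. The closest known reactions are the achiral acid-catalysed condensation of phenols with chalcones to 2,4-diaryl-4H-chromenes and chiral Brønsted acid catalysed Friedel–Crafts/cyclodehydration sequences of naphthols and electron-rich phenols with activated enones. The only new stereocentre, C4 of unit 1, is set by the catalyst, which holds both partners in its chiral pocket during C–C bond formation, because C2 and C3 of unit 2 are too far away to bias the face. Regiochemistry is secured by the substrate: attack para to the OH of 11 gives an adduct that cannot cyclise and reverts, C8 of unit 2 is blocked by bromine, and the 4→6 connectivity was fixed when the aldehyde was placed at C6. The chromene is sensitive to acid and air, so substoichiometric acid, molecular sieves, low temperature, exclusion of air and only a small excess of 11 are used, and 13 is taken directly into step 9.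

Step 9
Reactants: 13 (4S)-4H-chromene
Product: 15 tetra-O-benzylcatechin-(4α→6)-penta-O-benzyl-8-bromoepicatechin (3-OH of unit 1 free), via C3 alkylborane 14 (not isolated)
Conditions: BH3·SMe2, THF, 0 °C to rt; then NaOH, H2O2, 0 °C
Reagents that add atoms: hydrogen peroxide, OO (oxygen at C3 of unit 1); borane–dimethyl sulfide, [BH3-][S+](C)C (boron of 14 only)
Why: Brown hydroboration–oxidation of the enol ether puts boron on C3 (β to O1 and to the C2 aryl) and hydrogen on C2 in a syn addition from the face opposite the bulky C4 aryl, and oxidation with retention then gives the 2,3-trans-3,4-trans alcohol, so C2 (R) and C3 (S) are relayed from C4.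

Step 10
Reactants: 15 tetra-O-benzylcatechin-(4α→6)-penta-O-benzyl-8-bromoepicatechin
Product: 16 penta-O-benzylcatechin-(4α→6)-penta-O-benzyl-8-bromoepicatechin
Conditions: NaH, BnBr, Bu4NI (cat.), DMF, 0 °C to rt
Reagents that add atoms: benzyl bromide, BrCc1ccccc1
Why: Williamson etherification caps the new secondary alcohol so that it cannot trap the C4 cation of unit 2 later, and no centre is base-labile because no phenol is free.

Step 11
Reactants: 16 penta-O-benzylcatechin-(4α→6)-penta-O-benzyl-8-bromoepicatechin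
Product: 17 penta-O-benzyl-6,8-dibromocatechin-(4α→6)-penta-O-benzyl-8-bromoepicatechin
Conditions: NBS (2.2 equiv), CH2Cl2, −40 °C to 0 °C, dark
Reagents that add atoms: N-bromosuccinimide, O=C1CCC(=O)N1Br
Why: Electrophilic aromatic bromination goes to C6 and C8 of unit 1, the only free phloroglucinol-type positions, which caps them against self-condensation in step 15 and makes ring A of unit 1 poorer in electrons before the oxidation in step 12.

Step 12
Reactants: 17 penta-O-benzyl-6,8-dibromocatechin-(4α→6)-penta-O-benzyl-8-bromoepicatechin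
Product: 18 penta-O-benzyl-6,8-dibromocatechin-(4α→6)-penta-O-benzyl-8-bromo-4β-(2-ethoxyethoxy)epicatechin
Conditions: DDQ (2 equiv), 2-ethoxyethanol, CH2Cl2, rt
Reagents that add atoms: 2-ethoxyethanol, CCOCCO
Why: DDQ-mediated benzylic hydride abstraction at the C4 methylene of unit 2 and capture of the cation by the alcohol trans to the 3-benzyloxy group is the standard C4 activation of benzylated flavan-3-ols, and the only other ring A benzylic hydrogen, C4–H of unit 1, is a congested tertiary methine between two ortho-disubstituted rings, one of them dibrominated.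

Step 13
Reactants: 2 tetra-O-benzylepicatechin
Product: 19 tetra-O-benzyl-4β-(2-ethoxyethoxy)epicatechin
Conditions: DDQ (2 equiv), 2-ethoxyethanol, CH2Cl2, rt
Reagents that add atoms: 2-ethoxyethanol, CCOCCO
Why: The same DDQ benzylic oxidation with alcohol capture on the monomer should give the 4β ether, trans to the 3-OH.

Step 14
Reactants: 19 tetra-O-benzyl-4β-(2-ethoxyethoxy)epicatechin; 2 tetra-O-benzylepicatechin (4 equiv)
Product: 20 octa-O-benzylprocyanidin B2 (tetra-O-benzylepicatechin-(4β→8)-tetra-O-benzylepicatechin; both 3-OH free)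
Conditions: TMSOTf (cat.), CH2Cl2, −78 °C
Reagents that add atoms: none
Why: Lewis-acid ionisation of the C4 ether and Friedel–Crafts capture of the benzylic cation by C8 of excess 2 from the face trans to the 3-OH and the C2 aryl sets the 4β (4R) centre, and the excess of 2 suppresses self-condensation.

Step 15
Reactants: 18 upper-dimer electrophile; 20 octa-O-benzylprocyanidin B2 (1.5–2 equiv)
Product: 21 protected tetramer
Conditions: TMSOTf, CH2Cl2, −78 °C to −40 °C
Reagents that add atoms: none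
Why: Lewis-acid ionisation of the C4 ether of unit 2 and Friedel–Crafts capture by C8 of the upper unit of 20, its most nucleophilic position, trans to the 3-benzyloxy group and the C2 aryl, should set the 4β centre of unit 2, while the three bromine caps leave 18 no nucleophilic ring A carbon.

Step 16
Reactants: 21 protected tetramer
Product: 22 CNP0228086.1
Conditions: H2 (1 atm), Pd(OH)2/C, Et3N (3.5 equiv), THF/MeOH/H2O, rt; filtration and freeze-drying under Ar
Reagents that add atoms: none
Why: Catalytic hydrogenolysis cleaves the eighteen benzyl ethers and hydrodehalogenates the three aryl bromides in one operation, triethylamine takes up the HBr so that the acid-labile interflavan bonds are not exposed, and no stereocentre is touched.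

**Compound list**

1 | (−)-epicatechin | Oc1cc(O)c2c(c1)O[C@H](c1ccc(O)c(O)c1)[C@H](O)C2 | starting material
2 | tetra-O-benzylepicatechin (5,7,3′,4′-tetra-O-benzyl; 3-OH free) | c9ccccc9COc1cc(OCc9ccccc9)c2c(c1)O[C@H](c8ccc(OCc9ccccc9)c(OCc9ccccc9)c8)[C@H](O)C2 | intermediate
3 | penta-O-benzylepicatechin (3,5,7,3′,4′-penta-O-benzyl) | c9ccccc9COc1cc(OCc9ccccc9)c2c(c1)O[C@H](c8ccc(OCc9ccccc9)c(OCc9ccccc9)c8)[C@H](OCc9ccccc9)C2 | intermediate
4 | penta-O-benzyl-8-bromoepicatechin | c9ccccc9COc1cc(OCc9ccccc9)c2c(c1Br)O[C@H](c8ccc(OCc9ccccc9)c(OCc9ccccc9)c8)[C@H](OCc9ccccc9)C2 | intermediate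
5 | penta-O-benzyl-8-bromo-6-iodoepicatechin | c9ccccc9COc1c(I)c(OCc9ccccc9)c2c(c1Br)O[C@H](c8ccc(OCc9ccccc9)c(OCc9ccccc9)c8)[C@H](OCc9ccccc9)C2 | intermediate
6 | (penta-O-benzyl-8-bromoepicatechin-6-yl)magnesium chloride | c9ccccc9COc1c([Mg]Cl)c(OCc9ccccc9)c2c(c1Br)O[C@H](c8ccc(OCc9ccccc9)c(OCc9ccccc9)c8)[C@H](OCc9ccccc9)C2 | intermediate
7 | penta-O-benzyl-8-bromoepicatechin-6-carbaldehyde | c9ccccc9COc1c(C=O)c(OCc9ccccc9)c2c(c1Br)O[C@H](c8ccc(OCc9ccccc9)c(OCc9ccccc9)c8)[C@H](OCc9ccccc9)C2 | intermediate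
8 | 3′,4′-dihydroxyacetophenone | CC(=O)c1ccc(O)c(O)c1 | starting material
9 | 3′,4′-bis(benzyloxy)acetophenone | CC(=O)c1ccc(OCc2ccccc2)c(OCc2ccccc2)c1 | intermediate
10 | (E)-1-[3,4-bis(benzyloxy)phenyl]-3-(penta-O-benzyl-8-bromoepicatechin-6-yl)prop-2-en-1-one | O=C(c8ccc(OCc9ccccc9)c(OCc9ccccc9)c8)/C=C/c1c(OCc9ccccc9)c(Br)c2c(c1OCc9ccccc9)C[C@@H](OCc9ccccc9)[C@@H](c8ccc(OCc9ccccc9)c(OCc9ccccc9)c8)O2 | intermediate
11 | 3,5-bis(benzyloxy)phenol | Oc1cc(OCc2ccccc2)cc(OCc2ccccc2)c1 | starting material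
12 | 1-[3,4-bis(benzyloxy)phenyl]-3-[2,4-bis(benzyloxy)-6-hydroxyphenyl]-3-(penta-O-benzyl-8-bromoepicatechin-6-yl)propan-1-one (C3 configured as C4 of 13) | O=C(c8ccc(OCc9ccccc9)c(OCc9ccccc9)c8)C[C@@H](c1c(O)cc(OCc9ccccc9)cc1OCc9ccccc9)c1c(OCc9ccccc9)c(Br)c2c(c1OCc9ccccc9)C[C@@H](OCc9ccccc9)[C@@H](c8ccc(OCc9ccccc9)c(OCc9ccccc9)c8)O2 | intermediate
13 | (4S)-5,7-bis(benzyloxy)-2-[3,4-bis(benzyloxy)phenyl]-4-(penta-O-benzyl-8-bromoepicatechin-6-yl)-4H-chromene | c9ccccc9COc1cc(OCc9ccccc9)c2c(c1)OC(c8ccc(OCc9ccccc9)c(OCc9ccccc9)c8)=C[C@@H]2c1c(OCc9ccccc9)c(Br)c2c(c1OCc9ccccc9)C[C@@H](OCc9ccccc9)[C@@H](c8ccc(OCc9ccccc9)c(OCc9ccccc9)c8)O2 | intermediate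
14 | C3 alkylborane of the cap (3-BH2; 2,3-trans-3,4-trans; otherwise as 15) | c9ccccc9COc1cc(OCc9ccccc9)c2c(c1)O[C@H](c8ccc(OCc9ccccc9)c(OCc9ccccc9)c8)[C@@H](B)[C@@H]2c1c(OCc9ccccc9)c(Br)c2c(c1OCc9ccccc9)C[C@@H](OCc9ccccc9)[C@@H](c8ccc(OCc9ccccc9)c(OCc9ccccc9)c8)O2 | intermediate
15 | tetra-O-benzylcatechin-(4α→6)-penta-O-benzyl-8-bromoepicatechin (3-OH of unit 1 free) | c9ccccc9COc1cc(OCc9ccccc9)c2c(c1)O[C@H](c8ccc(OCc9ccccc9)c(OCc9ccccc9)c8)[C@@H](O)[C@@H]2c1c(OCc9ccccc9)c(Br)c2c(c1OCc9ccccc9)C[C@@H](OCc9ccccc9)[C@@H](c8ccc(OCc9ccccc9)c(OCc9ccccc9)c8)O2 | intermediate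
16 | penta-O-benzylcatechin-(4α→6)-penta-O-benzyl-8-bromoepicatechin | c9ccccc9COc1cc(OCc9ccccc9)c2c(c1)O[C@H](c8ccc(OCc9ccccc9)c(OCc9ccccc9)c8)[C@@H](OCc9ccccc9)[C@@H]2c1c(OCc9ccccc9)c(Br)c2c(c1OCc9ccccc9)C[C@@H](OCc9ccccc9)[C@@H](c8ccc(OCc9ccccc9)c(OCc9ccccc9)c8)O2 | intermediate
17 | penta-O-benzyl-6,8-dibromocatechin-(4α→6)-penta-O-benzyl-8-bromoepicatechin | c9ccccc9COc1c(Br)c(OCc9ccccc9)c2c(c1Br)O[C@H](c8ccc(OCc9ccccc9)c(OCc9ccccc9)c8)[C@@H](OCc9ccccc9)[C@@H]2c1c(OCc9ccccc9)c(Br)c2c(c1OCc9ccccc9)C[C@@H](OCc9ccccc9)[C@@H](c8ccc(OCc9ccccc9)c(OCc9ccccc9)c8)O2 | intermediate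
18 | penta-O-benzyl-6,8-dibromocatechin-(4α→6)-penta-O-benzyl-8-bromo-4β-(2-ethoxyethoxy)epicatechin | c9ccccc9COc1c(Br)c(OCc9ccccc9)c2c(c1Br)O[C@H](c8ccc(OCc9ccccc9)c(OCc9ccccc9)c8)[C@@H](OCc9ccccc9)[C@@H]2c1c(OCc9ccccc9)c(Br)c2c(c1OCc9ccccc9)[C@H](OCCOCC)[C@@H](OCc9ccccc9)[C@@H](c8ccc(OCc9ccccc9)c(OCc9ccccc9)c8)O2 | intermediate
19 | tetra-O-benzyl-4β-(2-ethoxyethoxy)epicatechin | c9ccccc9COc1cc(OCc9ccccc9)c2c(c1)O[C@H](c8ccc(OCc9ccccc9)c(OCc9ccccc9)c8)[C@H](O)[C@H]2OCCOCC | intermediate
20 | octa-O-benzylprocyanidin B2 (tetra-O-benzylepicatechin-(4β→8)-tetra-O-benzylepicatechin; both 3-OH free) | c1c(OCc9ccccc9)cc(OCc9ccccc9)c3c1O[C@H](c8ccc(OCc9ccccc9)c(OCc9ccccc9)c8)[C@H](O)[C@H]3c1c(OCc9ccccc9)cc(OCc9ccccc9)c3c1O[C@H](c8ccc(OCc9ccccc9)c(OCc9ccccc9)c8)[C@H](O)C3 | intermediate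
21 | protected tetramer | c9ccccc9COc1c(Br)c(OCc9ccccc9)c2c(c1Br)O[C@H](c8ccc(OCc9ccccc9)c(OCc9ccccc9)c8)[C@@H](OCc9ccccc9)[C@@H]2c1c(OCc9ccccc9)c(Br)c2c(c1OCc9ccccc9)[C@H](c1c(OCc9ccccc9)cc(OCc9ccccc9)c3c1O[C@H](c8ccc(OCc9ccccc9)c(OCc9ccccc9)c8)[C@H](O)[C@H]3c1c(OCc9ccccc9)cc(OCc9ccccc9)c3c1O[C@H](c8ccc(OCc9ccccc9)c(OCc9ccccc9)c8)[C@H](O)C3)[C@@H](OCc9ccccc9)[C@@H](c8ccc(OCc9ccccc9)c(OCc9ccccc9)c8)O2 | intermediate
22 | CNP0228086.1 | Oc1cc(O)c2c(c1)O[C@H](c1ccc(O)c(O)c1)[C@@H](O)[C@@H]2c1c(O)cc2c(c1O)[C@H](c1c(O)cc(O)c3c1O[C@H](c1ccc(O)c(O)c1)[C@H](O)[C@H]3c1c(O)cc(O)c3c1O[C@H](c1ccc(O)c(O)c1)[C@H](O)C3)[C@@H](O)[C@@H](c1ccc(O)c(O)c1)O2 | target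

**Step count and risks**

Total step count: 16. Longest linear sequence: 13 steps (steps 1–5, 7–12, 15, 16, from 1 to 22).

Steps most likely to fail:

Step 8 (the step with the proposed new method). What may go wrong: insufficient facial discrimination in the conjugate Friedel–Crafts addition, no turnover with the hindered, electron-rich enone, or acid-induced further reaction of the enol ether (protonation at C3 and capture of a second phenol). The fallback uses known chemistry, sets out from 5 and comes back at 13. Commercial 2,4,6-trihydroxybenzaldehyde is dibenzylated (BnBr 2 equiv, K2CO3, DMF; the chelated ortho OH stays free) to 2,4-bis(benzyloxy)-6-hydroxybenzaldehyde F1. Condensation of F1 with 9 under dry HCl in EtOAc at 0 °C gives the flavylium salt 5,7-bis(benzyloxy)-2-[3,4-bis(benzyloxy)phenyl]chromenylium chloride F2. The arylmagnesium 6, made from 5 as in step 5, is then added to F2 in THF at −78 °C instead of to DMF. Carbon nucleophiles add to flavylium salts at C4, so this forms the C4–C6 bond directly and gives 13 together with the C4 epimer of 13 F3, without facial control. The two are diastereomers, because unit 2 is enantiopure, and are separated by chromatography; the route continues from 13 at step 9.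

Step 12. What may go wrong: sluggish hydride abstraction from the bromine-bearing ring A of unit 2, with competing abstraction of the tertiary C4–H of unit 1 or over-oxidation. The fallback sets out from 16 and comes back at 18. Bromine–lithium exchange (n-BuLi, THF, −78 °C) and protonation with MeOH remove the C8 bromine of unit 2 and give penta-O-benzylcatechin-(4α→6)-penta-O-benzylepicatechin F4. Its ring A of unit 2 now has the electron-rich, halogen-free substitution for which the DDQ/2-ethoxyethanol oxidation is routine, and this gives penta-O-benzylcatechin-(4α→6)-penta-O-benzyl-4β-(2-ethoxyethoxy)epicatechin F5. NBS (3.1 equiv, CH2Cl2, −40 °C) then brominates C8 of unit 2 and C6 and C8 of unit 1 in the presence of the C4 ether and gives 18.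

Step 15. What may go wrong: slow capture of a congested cation (C4 of unit 2 lies next to the C5 benzyloxy group and the C6-linked unit 1), loss of regiocontrol between C8 of unit 3 and the C6 positions of 20, and acid-induced scrambling of interflavan bonds or over-alkylation of the product. The fallback replaces the 2 + 2 coupling by two single-unit extensions with orthogonal leaving groups; it sets out from 18 and comes back at 21. Exchange of the ether of 19 with benzyl mercaptan (TMSOTf cat., CH2Cl2, −78 °C) gives tetra-O-benzyl-4β-(benzylthio)epicatechin F6. F6 is used in excess as a monomeric nucleophile with 18 (TMSOTf, CH2Cl2, −78 °C; the sulfide is not ionised by the oxophilic silyl triflate) and reacts through its C8 to give the trimer thioether penta-O-benzyl-6,8-dibromocatechin-(4α→6)-penta-O-benzyl-8-bromoepicatechin-(4β→8)-tetra-O-benzyl-4β-(benzylthio)epicatechin F7. Thiophilic activation of F7 with AgBF4 (THF, 0 °C) in the presence of excess 2 then forms the last 4β→8 bond and gives 21.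

Further compounds
F1 | step 8 | 2,4-bis(benzyloxy)-6-hydroxybenzaldehyde | O=Cc1c(O)cc(OCc2ccccc2)cc1OCc1ccccc1
F2 | step 8 | 5,7-bis(benzyloxy)-2-[3,4-bis(benzyloxy)phenyl]chromenylium chloride | c9ccccc9COc1cc(OCc9ccccc9)c2ccc(-c8ccc(OCc9ccccc9)c(OCc9ccccc9)c8)[o+]c2c1.[Cl-]
F3 | step 8 | C4 epimer of 13 ((4R)-4H-chromene) | c9ccccc9COc1cc(OCc9ccccc9)c2c(c1)OC(c8ccc(OCc9ccccc9)c(OCc9ccccc9)c8)=C[C@H]2c1c(OCc9ccccc9)c(Br)c2c(c1OCc9ccccc9)C[C@@H](OCc9ccccc9)[C@@H](c8ccc(OCc9ccccc9)c(OCc9ccccc9)c8)O2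
F4 | step 12 | penta-O-benzylcatechin-(4α→6)-penta-O-benzylepicatechin | c9ccccc9COc1cc(OCc9ccccc9)c2c(c1)O[C@H](c8ccc(OCc9ccccc9)c(OCc9ccccc9)c8)[C@@H](OCc9ccccc9)[C@@H]2c1c(OCc9ccccc9)cc2c(c1OCc9ccccc9)C[C@@H](OCc9ccccc9)[C@@H](c8ccc(OCc9ccccc9)c(OCc9ccccc9)c8)O2
F5 | step 12 | penta-O-benzylcatechin-(4α→6)-penta-O-benzyl-4β-(2-ethoxyethoxy)epicatechin | c9ccccc9COc1cc(OCc9ccccc9)c2c(c1)O[C@H](c8ccc(OCc9ccccc9)c(OCc9ccccc9)c8)[C@@H](OCc9ccccc9)[C@@H]2c1c(OCc9ccccc9)cc2c(c1OCc9ccccc9)[C@H](OCCOCC)[C@@H](OCc9ccccc9)[C@@H](c8ccc(OCc9ccccc9)c(OCc9ccccc9)c8)O2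
F6 | step 15 | tetra-O-benzyl-4β-(benzylthio)epicatechin | c9ccccc9COc1cc(OCc9ccccc9)c2c(c1)O[C@H](c8ccc(OCc9ccccc9)c(OCc9ccccc9)c8)[C@H](O)[C@H]2SCc9ccccc9
F7 | step 15 | penta-O-benzyl-6,8-dibromocatechin-(4α→6)-penta-O-benzyl-8-bromoepicatechin-(4β→8)-tetra-O-benzyl-4β-(benzylthio)epicatechin | c9ccccc9COc1c(Br)c(OCc9ccccc9)c2c(c1Br)O[C@H](c8ccc(OCc9ccccc9)c(OCc9ccccc9)c8)[C@@H](OCc9ccccc9)[C@@H]2c1c(OCc9ccccc9)c(Br)c2c(c1OCc9ccccc9)[C@H](c1c(OCc9ccccc9)cc(OCc9ccccc9)c3c1O[C@H](c8ccc(OCc9ccccc9)c(OCc9ccccc9)c8)[C@H](O)[C@H]3SCc9ccccc9)[C@@H](OCc9ccccc9)[C@@H](c8ccc(OCc9ccccc9)c(OCc9ccccc9)c8)O2
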